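**Retrosynthetic overview**

1. Locants: ring A is the butenolide (C1(=O), O2, C3, C3a, C7a; C3 carries the Z-butylidene), ring B the cyclohexene (C3a, C4, C5, C6, C7, C7a), ring C the cyclobutane (C6, C7, C3', C8'; C8' carries the propyl group), ring D the lactone of the phthalide that is spiro at C3', ring E its benzene ring.
2. Enabling feature: spiro carbon C3' carries the lactone oxygen and the aryl group and sits next to C7, so ring C is a cyclobutanone in disguise. C7 hangs on C7a of the ring A double bond C3a=C7a, which holds C7 and C4 cis, and C6/C8' can be the two carbons of a Z-alkene.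
3. Disconnection 1 (ring D): C3'–aryl bond and lactone C–O bond, from the cyclobutanone and a 2-(ethoxycarbonyl)phenylmagnesium reagent; convex-face addition sets C3'.
4. Disconnection 2 (rings B and C together): intramolecular keteniminium–alkene (2+2) cycloaddition of a monocyclic butenolide amide, forming C6–C7 and C3'–C8' and setting C6, C7 and C8'; a C2-symmetric pyrrolidine auxiliary gives the absolute configuration.
5. Ring A comes from an enynoic acid (AgNO3, 5-exo-dig), built by acetoacetate dianion alkylation, enolate alkylation, enol triflate formation and Sonogashira coupling. Order of ring formation: A, then B and C in one operation, then D (E is bought).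

Key step: step 8

Auxiliary: whichever antipode of trans-2,5-dimethylpyrrolidine delivers the drawn enantiomer in step 8 is used in step 7.

**Route**

Step 1
Reactants: 1 (2Z)-hex-2-en-1-ol
Product: 2 (2Z)-1-bromohex-2-ene
Conditions: PBr3 (0.4 equiv), pyridine (cat.), Et2O, −10 °C
Reagents that add atoms: phosphorus tribromide, BrP(Br)Br
Why: Conversion of a primary allylic alcohol into the bromide with PBr3 runs by SN2 attack of bromide on the phosphite ester at low temperature, which should leave the Z double bond untouched.

Step 2
Reactants: 3 tert-butyl 3-oxobutanoate (tert-butyl acetoacetate); 2 (2Z)-1-bromohex-2-ene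
Product: 5 tert-butyl (6Z)-3-oxodec-6-enoate, via sodium lithium dianion 4 (not isolated)
Conditions: NaH, THF, 0 °C; n-BuLi, 0 °C; then 2, 0 °C → rt; dilute HCl
Reagents that add atoms: none
Why: The acetoacetate dianion alkylates at its terminal carbon in an SN2 reaction with the primary allylic bromide (dianion γ-alkylation), so the chain is extended with the Z-alkene intact.

Step 3
Reactants: 5 tert-butyl (6Z)-3-oxodec-6-enoate; 6 tert-butyl bromoacetate
Product: 7 di-tert-butyl 2-[(4Z)-oct-4-enoyl]butanedioate (racemic at C2)
Conditions: K2CO3, acetone, rt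
Reagents that add atoms: none
Why: C-alkylation of the β-keto ester enolate by the α-bromo ester (SN2) installs the two-carbon arm that becomes C7 and C3'; the new stereocenter does not matter because it becomes sp2 in step 4.

Step 4
Reactants: 7 di-tert-butyl 2-[(4Z)-oct-4-enoyl]butanedioate
Product: 9 di-tert-butyl (2Z)-2-{(4Z)-1-[(trifluoromethanesulfonyl)oxy]oct-4-en-1-ylidene}butanedioate (triflate cis to the conjugated ester), via sodium enolate 8 (not isolated)
Conditions: NaH, CH2Cl2, 0 °C; then Tf2O, −78 → 0 °C
Reagents that add atoms: trifluoromethanesulfonic anhydride, O=S(=O)(OS(=O)(=O)C(F)(F)F)C(F)(F)F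
Why: The sodium enolate is held as a six-membered chelate between the enolate oxygen and the conjugated ester carbonyl, and O-sulfonylation traps this geometry (Z-enol triflate formation from a β-keto ester).

Step 5
Reactants: 9 the Z-enol triflate; 10 pent-1-yne
Product: 11 di-tert-butyl (2Z)-2-[(9Z)-tridec-9-en-4-yn-6-ylidene]butanedioate (alkyne cis to the conjugated ester)
Conditions: Pd(PPh3)2Cl2 (5 mol %), CuI (10 mol %), iPr2NH, THF, rt
Reagents that add atoms: none
Why: Sonogashira coupling of the electron-poor vinyl triflate with the terminal alkyne proceeds with retention of the double-bond geometry.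

Step 6
Reactants: 11 the enyne diester
Product: 13 2-{(5Z)-5-butylidene-4-[(3Z)-hept-3-en-1-yl]-2-oxo-2,5-dihydrofuran-3-yl}acetic acid, via diacid 12 (not isolated)
Conditions: TFA, CH2Cl2, 0 °C → rt; evaporate; then AgNO3 (10 mol %), acetone, rt, dark
Reagents that add atoms: none
Why: Acidolysis frees both carboxylic acids, and AgNO3 then activates the alkyne for 5-exo-dig anti attack by the only carboxyl group cis to it (the acetic acid arm is trans and cannot reach); protodemetalation with retention should give the Z-butylidene butenolide (alkynoic acid cycloisomerisation).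

Step 7
Reactants: 13 the butenolide acetic acid; 14 trans-2,5-dimethylpyrrolidine (antipode chosen for the 6S,7R,8'R configuration of 19)
Product: 16 2-{(5Z)-5-butylidene-4-[(3Z)-hept-3-en-1-yl]-2-oxo-2,5-dihydrofuran-3-yl}-1-(trans-2,5-dimethylpyrrolidin-1-yl)ethan-1-one, via acid chloride 15 (not isolated)
Conditions: (COCl)2, DMF (cat.), CH2Cl2, 0 °C; then 14, iPr2NEt, CH2Cl2, −40 → 0 °C
Reagents that add atoms: none
Why: Acylation of the hindered secondary amine by the acid chloride (amide formation) gives the tertiary amide the key step needs and brings in the auxiliary stereocenters unchanged.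

Step 8
Reactants: 16 the butenolide amide
Product: 19 (6S,7R,8'R)-cyclobutanone (rings A and B as in the target; ring C with C3' as C=O bonded to C7 and C8'H(n-Pr) bonded to C6; H6, H7 and H8' all cis; propyl cis to C5), via keteniminium triflate 17 (not isolated), via cyclobutaniminium triflate 18 (not isolated)
Conditions: Tf2O, 2,6-di-tert-butyl-4-methylpyridine, ClCH2CH2Cl, 0 → 80 °C; then H2O, rt
Reagents that add atoms: water, O
Why: O-Triflation of the amide and loss of an allylic C7 proton give keteniminium 17 (C7=C3'=N+), whose electrophilic C3' is attacked by the distal carbon C8' of the tethered Z-alkene while C7 closes onto C6 in an asynchronous thermal (2+2) cycloaddition, and water then hydrolyses iminium salt 18 to the ketone and releases the amine. The closest known reaction type is the intramolecular keteniminium–alkene cycloaddition of ω-alkenyl tertiary amides, including its auxiliary-controlled form with amides of C2-symmetric trans-2,5-dimethylpyrrolidine. Ring B closes through the C6–C7 bond in the fused (tether-inside) mode over the four tether atoms C7a, C3a, C4 and C5, and ring C closes through the C3'–C8' bond as the four-membered ring of the (2+2) event. C6 and C7 become cis because the short tether forces both new bonds onto one face, C8' follows from suprafacial addition to the Z-alkene (propyl cis to C5), and the absolute sense is set by the auxiliary, whose methyl groups above and below the iminium carbon leave one diagonal approach of the alkene open. The step needs fused rather than bridged regiochemistry (secured by the tether length and the 1,2-disubstituted alkene), chemoselectivity against the butylidene group (held trans across C3a=C7a, out of reach) and against the ring A carbonyl (a weak nucleophile that would have to close a strained bicycle), and facial selectivity (auxiliary).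

Step 9
Reactants: 19 the cyclobutanone; 20 ethyl 2-iodobenzoate
Product: 23 CNP0248594.2, (3'R,6S,7R,8'R): 19 in which C3' has become the spiro C3 of a 2-benzofuran-1(3H)-one (lactone oxygen cis to C7a and propyl; aryl carbon cis to H6, H7 and H8'), via arylmagnesium chloride 21 (not isolated), via magnesium alkoxide 22 (not isolated)
Conditions: 20, iPrMgCl·LiCl, THF, −40 °C; then LaCl3·2LiCl, 19, −78 → 0 °C, then rt; dilute HCl
Reagents that add atoms: none
Why: The arylmagnesium reagent from iodine–magnesium exchange adds to the strained, most electrophilic carbonyl (LaCl3·2LiCl curbs enolisation) from the convex face of the bicyclo[4.2.0] unit, the face flanked by H7 and H8' and not by ring B and the propyl group, which should put the aryl group cis to those hydrogens; the alkoxide then closes onto the neighbouring ester to give the spiro phthalide (1,2-addition followed by lactonisation).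

**Compound list**

1 | (2Z)-hex-2-en-1-ol | CCC/C=C\CO | starting material
2 | (2Z)-1-bromohex-2-ene | CCC/C=C\CBr | intermediate
3 | tert-butyl 3-oxobutanoate | CC(=O)CC(=O)OC(C)(C)C | starting material
4 | sodium lithium dianion of 3 | [Na+].[Li+].C=C([O-])C=C([O-])OC(C)(C)C | intermediate
5 | tert-butyl (6Z)-3-oxodec-6-enoate | CCC/C=C\CCC(=O)CC(=O)OC(C)(C)C | intermediate
6 | tert-butyl bromoacetate | BrCC(=O)OC(C)(C)C | starting material
7 | di-tert-butyl 2-[(4Z)-oct-4-enoyl]butanedioate | CCC/C=C\CCC(=O)C(CC(=O)OC(C)(C)C)C(=O)OC(C)(C)C | intermediate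
8 | sodium (Z)-enolate of 7 | [Na+].[O-]/C(CC/C=C\CCC)=C(/CC(=O)OC(C)(C)C)C(=O)OC(C)(C)C | intermediate
9 | di-tert-butyl (2Z)-2-{(4Z)-1-[(trifluoromethanesulfonyl)oxy]oct-4-en-1-ylidene}butanedioate | FC(F)(F)S(=O)(=O)O/C(CC/C=C\CCC)=C(/CC(=O)OC(C)(C)C)C(=O)OC(C)(C)C | intermediate
10 | pent-1-yne | CCCC#C | starting material
11 | di-tert-butyl (2Z)-2-[(9Z)-tridec-9-en-4-yn-6-ylidene]butanedioate | CCCC#C/C(CC/C=C\CCC)=C(/CC(=O)OC(C)(C)C)C(=O)OC(C)(C)C | intermediate
12 | (2Z)-2-[(9Z)-tridec-9-en-4-yn-6-ylidene]butanedioic acid | CCCC#C/C(CC/C=C\CCC)=C(/CC(=O)O)C(=O)O | intermediate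
13 | 2-{(5Z)-5-butylidene-4-[(3Z)-hept-3-en-1-yl]-2-oxo-2,5-dihydrofuran-3-yl}acetic acid | CCC/C=C1\OC(=O)C(CC(=O)O)=C1CC/C=C\CCC | intermediate
14 | trans-2,5-dimethylpyrrolidine (one enantiomer; hand of the auxiliary not drawn here or in 16 to 18) | CC1CCC(C)N1 | starting material
15 | acid chloride of 13 | CCC/C=C1\OC(=O)C(CC(=O)Cl)=C1CC/C=C\CCC | intermediate
16 | 2-{(5Z)-5-butylidene-4-[(3Z)-hept-3-en-1-yl]-2-oxo-2,5-dihydrofuran-3-yl}-1-(trans-2,5-dimethylpyrrolidin-1-yl)ethan-1-one | CCC/C=C1\OC(=O)C(CC(=O)N2C(C)CCC2C)=C1CC/C=C\CCC | intermediate
17 | keteniminium triflate from 16 (C7=C3'=N+) | CCC/C=C1\OC(=O)C(C=C=[N+]2C(C)CCC2C)=C1CC/C=C\CCC.[O-]S(=O)(=O)C(F)(F)F | intermediate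
18 | cyclobutaniminium triflate (iminium of 19 with the auxiliary) | CCC/C=C1\OC(=O)C2=C1CC[C@H]1[C@@H](CCC)C(=[N+]3C(C)CCC3C)[C@@H]21.[O-]S(=O)(=O)C(F)(F)F | intermediate
19 | (6S,7R,8'R)-cyclobutanone | CCC/C=C1\OC(=O)C2=C1CC[C@H]1[C@@H](CCC)C(=O)[C@@H]21 | intermediate
20 | ethyl 2-iodobenzoate | CCOC(=O)c1ccccc1I | starting material
21 | [2-(ethoxycarbonyl)phenyl]magnesium chloride | CCOC(=O)c1ccccc1[Mg]Cl | intermediate
22 | chloromagnesium alkoxide of the C3' tertiary cyclobutanol carrying 2-(ethoxycarbonyl)phenyl | CCC/C=C1\OC(=O)C2=C1CC[C@H]1[C@@H](CCC)[C@@](c3ccccc3C(=O)OCC)(O[Mg]Cl)[C@@H]21 | intermediate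
23 | CNP0248594.2, (3'R,6S,7R,8'R) | CCC/C=C1\OC(=O)C2=C1CC[C@H]1[C@@H](CCC)[C@@]3(OC(=O)c4ccccc43)[C@@H]21 | target

**Step count and risks**

Total steps: 9. Longest linear sequence: 9 steps (steps 1 to 9; every other component is purchased).

Most likely to fail:

1. Step 8. The auxiliary may discriminate poorly between the two faces of the keteniminium, or the keteniminium carbon may be captured by the ring A carbonyl oxygen and decompose on heating before it cycloadds. Fallback, setting out from acid 13 and coming back at 19: acid chloride 15, made as in step 7, is added slowly to Et3N in toluene at 110 °C under high dilution. Dehydrochlorination should give the vinylketene 2-{(5Z)-5-butylidene-4-[(3Z)-hept-3-en-1-yl]-2-oxo-2,5-dihydrofuran-3-yl}ethen-1-one F1. This undergoes the thermal intramolecular ketene–alkene (2+2) cycloaddition across the same tether to the racemic cyclobutanone, that is 19 together with the enantiomer of cyclobutanone 19 F2. The two are separated by preparative chromatography on a cellulose tris(3,5-dimethylphenylcarbamate) stationary phase, and 19 goes on to step 9. The ketene is less electrophilic than the keteniminium, so capture by the lactone carbonyl is less of a threat, at the price of a resolution.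

2. Step 9. Addition of the hindered, ester-chelated arylmagnesium reagent may be slow, so that deprotonation at the allylic C7 position competes, or the enol lactone of ring A may be opened by the reagent or by the ethoxide released on lactonisation. Fallback, setting out from 19 and coming back at 23: 1-bromo-2-iodobenzene is converted with iPrMgCl·LiCl (THF, −20 °C) into (2-bromophenyl)magnesium chloride F3. With LaCl3·2LiCl this smaller nucleophile adds to 19 at −78 °C from the same convex face to give the C3' tertiary cyclobutanol carrying 2-bromophenyl F4. Carbonylation (Pd(OAc)2, 1,3-bis(diphenylphosphino)propane, CO 1 atm, Et3N, DMF, 80 °C) then inserts CO into the C–Br bond and the tertiary hydroxyl closes the lactone to 23, with no alkoxide released.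

3. Step 1. Partial Z-to-E isomerisation or allylic transposition may occur while the bromide is formed, stored and alkylated; because step 8 is stereospecific, any E-alkene would surface as the C8' epimer. Fallback, setting out from 3 and coming back at 5: commercial hex-2-yn-1-ol is converted with PBr3 into 1-bromohex-2-yne F5. Dianion 4 is alkylated with it to give tert-butyl 3-oxodec-6-ynoate F6. Semihydrogenation (H2 1 atm, Pd on CaCO3 poisoned with Pb(OAc)2, quinoline, EtOAc) should then deliver 5 with the Z geometry set by syn addition of hydrogen.

**Further compounds**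

F1 | step 8 | 2-{(5Z)-5-butylidene-4-[(3Z)-hept-3-en-1-yl]-2-oxo-2,5-dihydrofuran-3-yl}ethen-1-one | CCC/C=C1\OC(=O)C(C=C=O)=C1CC/C=C\CCC
F2 | step 8 | enantiomer of cyclobutanone 19 | CCC/C=C1\OC(=O)C2=C1CC[C@@H]1[C@H](CCC)C(=O)[C@H]21
F3 | step 9 | (2-bromophenyl)magnesium chloride | Brc1ccccc1[Mg]Cl
F4 | step 9 | C3' tertiary cyclobutanol carrying 2-bromophenyl | CCC/C=C1\OC(=O)C2=C1CC[C@H]1[C@@H](CCC)[C@@](c3ccccc3Br)(O)[C@@H]21
F5 | step 1 | 1-bromohex-2-yne | CCCC#CCBr
F6 | step 1 | tert-butyl 3-oxodec-6-ynoate | CCCC#CCCC(=O)CC(=O)OC(C)(C)C
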